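**Retrosynthetic overview**
1. Cut C3–C4, C1–OAr and C1–O2 of the bridged acetal in one operation with no by-product. This gives 4-hydroxy-2-methoxy-6-(prop-1-ynyl)isophthalaldehyde and 6-hydroxy-8-methoxy-3-methylisoquinoline-7-carbaldehyde. The alkyne serves as the latent enol ether and acetyl group.
2. The isoquinoline aldehyde comes from the same alkynyl dialdehyde and NH3.
3. The alkynyl dialdehyde comes from an aryl bromide and propyne (Sonogashira).
4. The bromide's OH/OMe pattern comes from 4-bromo-2,6-difluoroisophthalaldehyde by two site-complementary SNAr reactions. That dialdehyde comes from 1-bromo-3,5-difluorobenzene by double lithiation–formylation.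
5. Ring order: pyridine ring E forms first. In the last step a transient pyran ring forms and is traded for ring B (isochroman) and ring C (1,3-dioxine), which close together.

Assumption: in the fallback cyclization of F2, the sense of induction of the (R)-configured phosphate is assigned by analogy only. Both antipodes of the catalyst are available, and the (S)-catalyst is used there if the mirror image is obtained. For step 5, the phosphate enantiomer that gives the target is chosen by trial.

Locants used below (isochroman numbering of the target): C1 is the acetal CH, O2 the bridging oxygen, C3 the CH bonded to isoquinoline C7′, and C4 the CH bearing acetyl. Ring A is the benzene bearing CHO, OH and OMe. Rings D and E are the isoquinoline carbocycle and pyridine.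

**Step 1**
Reactants: 1 1-bromo-3,5-difluorobenzene
Product: 4 4-bromo-2,6-difluorobenzene-1,3-dicarbaldehyde, via lithium amino alkoxide 2 (not isolated), via dilithium bis(amino alkoxide) 3 (not isolated)
Conditions: LiN(iPr)2 (1.05 equiv), THF, −78 °C; DMF (1.05 equiv), −78 °C; LiN(iPr)2 (1.3 equiv), −78 °C; DMF (2 equiv), −78 → −20 °C; 2 M HCl
Reagents that add atoms: N,N-dimethylformamide, CN(C)C=O
Why: This is directed ortho-lithiation/formylation run twice in one pot: the first base removes the most acidic H between the two fluorines, the DMF adduct 2 survives at −78 °C as an in situ protected aldehyde (α-amino alkoxide protection), and the only ring hydrogens left are the two equivalent ones between F and Br, so only one dialdehyde can form and no stereocentre survives hydrolysis.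

**Step 2**
Reactants: 4 4-bromo-2,6-difluorobenzene-1,3-dicarbaldehyde
Product: 7 4-bromo-6-hydroxy-2-methoxybenzene-1,3-dicarbaldehyde, via fluoro tert-butyl ether 5 (not isolated), via methoxy tert-butyl ether 6 (not isolated)
Conditions: KOtBu (1.0 equiv), THF, −78 → −20 °C; NaOMe (1.1 equiv), MeOH, 0 °C → rt; evaporate; CF3CO2H/CH2Cl2 1:4, rt
Reagents that add atoms: potassium tert-butoxide, CC(C)(C)[O-].[K+]; sodium methoxide, C[O-].[Na+]
Why: In this sequential nucleophilic aromatic substitution, bulky tert-butoxide takes the C6 fluoride (ortho/para to the formyl groups, one open flank), methoxide then displaces the fluoride wedged between both formyl groups (F leaves far faster than Br in SNAr), and acid unmasks the phenol by E1 loss of isobutene, so the OH/OMe pattern is fixed without any selective (de)methylation and no stereocentre is formed.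

**Step 3**
Reactants: 7 4-bromo-6-hydroxy-2-methoxybenzene-1,3-dicarbaldehyde; 8 propyne
Product: 9 4-hydroxy-2-methoxy-6-(prop-1-yn-1-yl)benzene-1,3-dicarbaldehyde
Conditions: propyne (3 equiv), PdCl2(PPh3)2 (3 mol %), CuI (5 mol %), Et3N, DMF, 50 °C, sealed tube
Reagents that add atoms: none
Why: This is a Sonogashira coupling in which the bromide ortho/para to two formyl groups adds readily to zerovalent palladium, the phenol is tolerated as its ammonium phenoxide, and the aldehydes are inert to the tertiary amine.

**Step 4**
Reactants: 9 4-hydroxy-2-methoxy-6-(prop-1-yn-1-yl)benzene-1,3-dicarbaldehyde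
Product: 10 6-hydroxy-8-methoxy-3-methylisoquinoline-7-carbaldehyde
Conditions: NH3 (7 M in MeOH, 10 equiv), AgOSO2CF3 (5 mol %), 50 °C, sealed tube; then 1 M citric acid (pH 4–5), rt
Reagents that add atoms: ammonia, N
Why: Imination followed by silver-assisted 6-endo-dig aza-annulation of the o-alkynylbenzaldimine aromatizes irreversibly to the isoquinoline, whereas the aldimine at the other formyl group (both ortho positions blocked, no alkyne next to it) is hydrolysed back on the acidic work-up.

**Step 5**
Reactants: 9 4-hydroxy-2-methoxy-6-(prop-1-yn-1-yl)benzene-1,3-dicarbaldehyde; 10 6-hydroxy-8-methoxy-3-methylisoquinoline-7-carbaldehyde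
Product: 13 target CNP0584953.1 (1R,3R,4S), via isochromen-6-one 11 (not isolated), via mixed aryl acetal 12 (not isolated)
Conditions: 9, silver 3,3'-bis(2,4,6-triisopropylphenyl)-1,1'-binaphthyl-2,2'-diyl phosphate (10 mol %, same enantiomer as the acid), 4 Å MS, ClCH2CH2Cl, 40 °C, 1 h; then added over 6 h to 10 (1.5 equiv) + 3,3'-bis(2,4,6-triisopropylphenyl)-1,1'-binaphthyl-2,2'-diyl hydrogen phosphate (10 mol %, the enantiomer that gives (1R,3R,4S)-13), CH2Cl2, −30 °C, 48 h; neutral silica, no base
Reagents that add atoms: none
Why: Proposed new method: the silver phosphate drives 6-endo-dig attack of the formyl oxygen on the alkyne (known cycloisomerization of o-alkynylbenzaldehydes to 2-benzopyrylium ions, resting here as the neutral quinone methide 11), the phenol of 10 adds reversibly at C1 to give the racemizing acetal 12 (known 1-alkoxyisochromene formation), and inside the chiral phosphate ion pair the enol-ether carbon C4 of (S)-12 attacks the tethered formyl group (Mukaiyama-aldol/Prins type, C=C and C=O antiperiplanar, product-like eight-membered transition state) while the new oxygen on C3 displaces the pyran oxygen from C1 from the rear and releases it as the acetyl C=O, so rings B and C close together; C3 (R) is set by the phosphate-selected aldehyde face in a dynamic kinetic resolution of 12, C1 (R) by inversion in the bridging step, and C4 (S, acetyl cis to the isoquinoline carbon, H on the convex face) because only the anti-aldol adduct places its oxygen for rear-side displacement while the syn adduct reverts; the closest known reaction types are relay silver or gold/chiral phosphoric acid catalysis of isobenzopyrylium ions, alkyne–carbonyl metathesis, and acid-catalysed bicyclic acetalization of salicylaldehydes with enol ethers.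

**Compound list**
1 | 1-bromo-3,5-difluorobenzene | Fc1cc(Br)cc(F)c1 | starting material
2 | lithium (4-bromo-2,6-difluorophenyl)(dimethylamino)methanolate (racemic) | [Li+].[O-]C(N(C)C)c1c(F)cc(Br)cc1F | intermediate
3 | dilithium bis(dimethylamino-methanolate) of 4 (diastereomer mixture, centres lost on hydrolysis) | [Li+].[Li+].[O-]C(N(C)C)c1c(F)c(C([O-])N(C)C)c(Br)cc1F | intermediate
4 | 4-bromo-2,6-difluorobenzene-1,3-dicarbaldehyde | O=Cc1c(F)c(C=O)c(Br)cc1F | intermediate
5 | 4-bromo-6-tert-butoxy-2-fluorobenzene-1,3-dicarbaldehyde | O=Cc1c(F)c(C=O)c(Br)cc1OC(C)(C)C | intermediate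
6 | 4-bromo-6-tert-butoxy-2-methoxybenzene-1,3-dicarbaldehyde | COc1c(C=O)c(Br)cc(OC(C)(C)C)c1C=O | intermediate
7 | 4-bromo-6-hydroxy-2-methoxybenzene-1,3-dicarbaldehyde | COc1c(C=O)c(Br)cc(O)c1C=O | intermediate
8 | propyne | CC#C | starting material
9 | 4-hydroxy-2-methoxy-6-(prop-1-yn-1-yl)benzene-1,3-dicarbaldehyde | CC#Cc1cc(O)c(C=O)c(OC)c1C=O | intermediate
10 | 6-hydroxy-8-methoxy-3-methylisoquinoline-7-carbaldehyde | COc1c(C=O)c(O)cc2cc(C)ncc12 | intermediate
11 | 8-methoxy-3-methyl-6-oxo-6H-isochromene-7-carbaldehyde | CC1=CC2=CC(=O)C(C=O)=C(OC)C2=CO1 | intermediate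
12 | (1S)-1-[(7-formyl-8-methoxy-3-methylisoquinolin-6-yl)oxy]-6-hydroxy-8-methoxy-3-methyl-1H-isochromene-7-carbaldehyde (reacting enantiomer; racemizes through 11) | COc1c(C=O)c(O)cc2C=C(C)O[C@@H](Oc3cc4cc(C)ncc4c(OC)c3C=O)c12 | intermediate
13 | (1R,3R,4S)-4-acetyl-7-formyl-6-hydroxy-8-methoxyisochroman whose C1 is bonded to O-6′ and whose C3 is bonded to C-7′ of 8′-methoxy-3′-methylisoquinoline (2,9-dioxabicyclo[3.3.1]nonane core, acetyl cis to C-7′) | COc1c(C=O)c(O)cc2c1[C@H]1Oc3cc4cc(C)ncc4c(OC)c3[C@H](O1)[C@H]2C(C)=O | target

**Totals:** 5 steps; longest linear sequence 5 (1 → 4 → 7 → 9 → 10 → 13).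

**Steps most likely to fail**

**Step 5.** There are four risks.
- 9 and 11 carry their own salicylaldehyde unit and can oligomerize. An excess of 10 and slow addition are meant to counter this.
- The isoquinoline nitrogen buffers the acid and binds silver.
- The endo-acetyl product is the kinetic C4 epimer and may drift to the exo epimer.
- The ee is unproven.

The fallback sets out from 9 and 10 and separates C–C bond formation from ring closure. Hydrate 9 (AgOSO2CF3 cat., wet acetone) to 4-hydroxy-2-methoxy-6-(2-oxopropyl)benzene-1,3-dicarbaldehyde F1. Condense it with 10 (TiCl4, pyridine, THF, 0 °C, Knoevenagel type) to 4-hydroxy-6-[(1E)-1-(6-hydroxy-8-methoxy-3-methylisoquinolin-7-yl)-3-oxobut-1-en-2-yl]-2-methoxybenzene-1,3-dicarbaldehyde F2, which has the two aryl groups cis. Then close both rings with (R)-3,3'-bis(2,4,6-triisopropylphenyl)-1,1'-binaphthyl-2,2'-diyl hydrogen phosphate by hemiacetalization and intramolecular oxa-Michael addition, a known cascade type. C3 is set in the oxa-Michael step, C1 by the bridge, and C4 by protonation of the enol from the convex face. The fallback comes back at 13.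

**Step 1.** The second metalation may be slow on the anionic adduct 2, or benzyne formation or halogen dance may intervene. The fallback sets out from 1 and uses a covalent protecting group. A single lithiation/DMF quench gives 4-bromo-2,6-difluorobenzaldehyde F3. Ethylene glycol with TsOH gives 2-(4-bromo-2,6-difluorophenyl)-1,3-dioxolane F4. LiN(iPr)2 then DMF gives 6-bromo-3-(1,3-dioxolan-2-yl)-2,4-difluorobenzaldehyde F5. Aqueous HCl brings the sequence back at 4.

**Step 2.** tert-Butoxide may deformylate the 2,6-disubstituted aldehyde or give poor site selectivity. The fallback sets out from 4 and relies on electronic para preference with true hydroxylation followed by isolated protection. KOH in DMSO/H2O at 0 °C gives 4-bromo-2-fluoro-6-hydroxybenzene-1,3-dicarbaldehyde F6. MOMCl with iPr2NEt gives 4-bromo-2-fluoro-6-(methoxymethoxy)benzene-1,3-dicarbaldehyde F7. NaOMe in MeOH on this neutral ring gives 4-bromo-2-methoxy-6-(methoxymethoxy)benzene-1,3-dicarbaldehyde F8. Aqueous HCl in THF brings the sequence back at 7.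

**Further compounds**
F1 | step 5 | 4-hydroxy-2-methoxy-6-(2-oxopropyl)benzene-1,3-dicarbaldehyde | CC(=O)Cc1cc(O)c(C=O)c(OC)c1C=O
F2 | step 5 | 4-hydroxy-6-[(1E)-1-(6-hydroxy-8-methoxy-3-methylisoquinolin-7-yl)-3-oxobut-1-en-2-yl]-2-methoxybenzene-1,3-dicarbaldehyde | CC(=O)/C(=C/c1c(O)cc2cc(C)ncc2c1OC)c1cc(O)c(C=O)c(OC)c1C=O
F3 | step 1 | 4-bromo-2,6-difluorobenzaldehyde | O=Cc1c(F)cc(Br)cc1F
F4 | step 1 | 2-(4-bromo-2,6-difluorophenyl)-1,3-dioxolane | Fc1cc(Br)cc(F)c1C1OCCO1
F5 | step 1 | 6-bromo-3-(1,3-dioxolan-2-yl)-2,4-difluorobenzaldehyde | O=Cc1c(Br)cc(F)c(C2OCCO2)c1F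
F6 | step 2 | 4-bromo-2-fluoro-6-hydroxybenzene-1,3-dicarbaldehyde | O=Cc1c(F)c(C=O)c(Br)cc1O
F7 | step 2 | 4-bromo-2-fluoro-6-(methoxymethoxy)benzene-1,3-dicarbaldehyde | COCOc1cc(Br)c(C=O)c(F)c1C=O
F8 | step 2 | 4-bromo-2-methoxy-6-(methoxymethoxy)benzene-1,3-dicarbaldehyde | COCOc1cc(Br)c(C=O)c(OC)c1C=O
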